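If I had to commit within the hour to a share for this flask, I first asked which given number could spoil it.

in all of them: solid substrate 0.069 M; second catalyst 10 mol%
- maple: reagent 1 equiv; free catalyst 3.4 mol%; run made earlier
- oak: reagent 1 equiv; free catalyst 7.5 mol%; run made earlier
- flask: reagent 1.00 equiv; free catalyst 5 mol%; time 6.0 d

| run | time / d | target / % | side product / % |
|---|---|---|---|
| maple | 0.417 | 67.0 | 12.5 |
| maple | 0.833 | 85.2 | 14.2 |
| maple | 1.25 | 85.8 | 14.0 |
| maple | 2.50 | 85.9 | 13.7 |
| maple | 5.00 | 86.0 | 14.1 |
| oak | 1.04 | 90.0 | 10.2 |
| oak | 2.08 | 89.2 | 10.5 |
| oak | 3.00 | 89.7 | 10.8 |
| oak | 4.00 | 90.0 | 10.6 |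
| oak | 5.00 | 89.6 | 10.1 |

(readings scatter by 0.3 percentage points)

- percent here means solid substrate units held: one side product counts as two
- solid substrate is a solid; its amount is given per volume of the solution
- at the start none of the solid substrate is in solution

* share of target in target plus side product at 1.0 h
* share of target in target plus side product at 12 h
* share of target in target plus side product at 6.0 d

The end time could not: from 1.25 d to 5.00 d, maple's target moved by 0.2 percentage points, against a scatter of 0.3 points. Second catalyst and reagent stood the same in both runs, so these readings could not price them. The loading of free catalyst could matter. Over the last 3 readings, side product per target was 0.162 in maple and 0.117 in oak. That moved the share from 86.0 % to 89.5 %, a step of 3.5 points.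

Going in a straight line between the two loadings, I took 0.145 as this flask's side ratio, the side product per target on the plateau. That meant a final share of 87.4 %. I gave no figure for 1.0 h, which lies earlier than any reading.

The forecast, a little above my share at the end, said 90 %, 87.4 % and 88 %, reasoning that “side product forms mainly while solid keeps dissolved substrate high”.

The flask gave 94.8 %, 87.0 % and 87.7 %, inside the forecast's margins.

    solid substrate ⇌ starting material, rate k1*(cs1 - [starting material]) while solid is left; crystals form when [starting material] > cs1 (solubility = 32.0 mM, k = 0.00900 min⁻¹)
    free catalyst ⇌ dormant form (K = 0.490, k = 0.00490 min⁻¹)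
    starting material + open intermediate → side product (k = 0.130 M⁻¹ min⁻¹)
    reagent + catalyst intermediate → second catalyst + target (k = 4.80 M⁻¹ min⁻¹)
    second catalyst + open intermediate ⇌ catalyst intermediate (K = 20.0 M⁻¹, k = 47.0 M⁻¹ min⁻¹)
    starting material + free catalyst → free catalyst + open intermediate (k = 3.60 M⁻¹ min⁻¹)

The flask's side ratio came to 0.141, against my 0.145. In these equations, with [starting material], [reagent] and [open intermediate] held and the catalyst intermediate at its equilibrium, side product per target goes as one over [second catalyst]. For the neighbouring flask, with a quarter of the second catalyst, 2.5 mol%, my ratio scaled up to 0.578. That flask gave 0.379, with 27.5 % side product and a share of 72.5 % at 6.0 d.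

Readings and results come from a simulation from invented constants; scatter was added.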